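**Assumption:** 3,5,7-tribromoindole is achiral (planar, no stereocentre), so "single enantiomer" simply means the compound itself; the only stereo-element in the route is the Z double bond of the vinyl azide.

**Retrosynthetic overview**
- The C3–Br bond is made last, by electrophilic bromination of 5,7-dibromoindole at its most nucleophilic position.
- 5,7-Dibromoindole comes from its 2-carboxylic acid by decarboxylation, and the acid from its ethyl ester.
- The pyrrole ring is the only ring formed (the benzene ring is bought): Hemetsberger–Knittel thermolysis of ethyl (Z)-2-azido-3-(3,5-dibromophenyl)acrylate. The aryl group is symmetrical, so both ortho C–H positions are equivalent and only the 5,7-pattern can form.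
- The vinyl azide comes from an intermolecular aldol condensation of 3,5-dibromobenzaldehyde with ethyl azidoacetate, which makes the future C2–C3 bond; ethyl azidoacetate comes from ethyl bromoacetate and NaN3.

**Route**

Step 1
Reactants: 1 ethyl bromoacetate
Product: 2 ethyl azidoacetate
Conditions: NaN3 (1.3 equiv), acetone/H2O 3:1, rt, 16 h; extract into Et2O, concentrate below 30 °C, use crude (not distilled, blast shield)
Reagents that add atoms: sodium azide, [Na+].[N-]=[N+]=[N-]
Why: SN2 displacement of a primary α-bromo ester by azide is fast and clean, and no stereocentre is involved.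

Step 2
Reactants: 2 ethyl azidoacetate; 3 3,5-dibromobenzaldehyde
Product: 5 ethyl (2Z)-2-azido-3-(3,5-dibromophenyl)prop-2-enoate, via β-hydroxy azido ester 4 (not isolated)
Conditions: NaOEt (4 equiv), 2 (4 equiv), EtOH/THF, −15 to 0 °C, 4 h; pour onto ice-water, filter
Reagents that add atoms: none
Why: Intermolecular aldol condensation (Knoevenagel type, first stage of the Hemetsberger–Knittel synthesis) of the azidoacetate enolate with a non-enolisable, electron-poor aldehyde, followed by E1cB loss of hydroxide that erases the two transient stereocentres of 4 and gives the Z alkene (aryl trans to the ester).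

Step 3
Reactants: 5 ethyl (2Z)-2-azido-3-(3,5-dibromophenyl)prop-2-enoate
Product: 7 ethyl 5,7-dibromo-1H-indole-2-carboxylate, via 2H-azirine 6 (not isolated)
Conditions: xylenes, 140 °C, slow addition of 5 (final 0.05 M), 3 h
Reagents that add atoms: none
Why: Hemetsberger–Knittel thermolysis, in which loss of N2 gives the racemic, transient azirine/vinyl nitrene that cyclises onto an ortho C–H and aromatises by hydrogen shift; the two ortho positions are equivalent, so only the 5,7-dibromo isomer can form.

Step 4
Reactants: 7 ethyl 5,7-dibromo-1H-indole-2-carboxylate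
Product: 9 5,7-dibromo-1H-indole-2-carboxylic acid, via sodium carboxylate 8 (not isolated)
Conditions: NaOH (3 equiv), EtOH/H2O 3:1, 80 °C, 2 h; then 2 M HCl to pH 2, filter
Reagents that add atoms: sodium hydroxide, [Na+].[OH-]
Why: Ester saponification followed by acidification is routine, and aryl bromides and the indole N–H are inert to aqueous hydroxide at this temperature.

Step 5
Reactants: 9 5,7-dibromo-1H-indole-2-carboxylic acid
Product: 10 5,7-dibromo-1H-indole
Conditions: Cu powder (0.2 equiv), quinoline, 215 °C, N2, 1.5 h; EtOAc, wash with 2 M HCl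
Reagents that add atoms: none
Why: Copper-mediated thermal protodecarboxylation of an indole-2-carboxylic acid in quinoline is the classical way to finish a Hemetsberger sequence and normally leaves ring bromides untouched in the absence of added base.

Step 6
Reactants: 10 5,7-dibromo-1H-indole
Product: 11 3,5,7-tribromo-1H-indole
Conditions: NBS (1.02 equiv), DMF, 0 °C, 1 h, dark; pour into ice-water containing NaHCO3/Na2S2O3
Reagents that add atoms: N-bromosuccinimide, O=C1CCC(=O)N1Br
Why: Electrophilic aromatic bromination goes at C3, the enamine-like and most nucleophilic indole position, while the two ring bromines deactivate the benzene ring and make the 3-bromoindole product more stable.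

**Compound list**
1 | ethyl bromoacetate | CCOC(=O)CBr | starting material
2 | ethyl azidoacetate | CCOC(=O)CN=[N+]=[N-] | intermediate
3 | 3,5-dibromobenzaldehyde | O=Cc1cc(Br)cc(Br)c1 | starting material
4 | ethyl 2-azido-3-(3,5-dibromophenyl)-3-hydroxypropanoate (racemic syn/anti mixture; not isolated) | CCOC(=O)C(N=[N+]=[N-])C(O)c1cc(Br)cc(Br)c1 | intermediate
5 | ethyl (2Z)-2-azido-3-(3,5-dibromophenyl)prop-2-enoate | CCOC(=O)/C(N=[N+]=[N-])=C/c1cc(Br)cc(Br)c1 | intermediate
6 | ethyl 2-(3,5-dibromophenyl)-2H-azirine-3-carboxylate (racemic; not isolated) | CCOC(=O)C1=NC1c1cc(Br)cc(Br)c1 | intermediate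
7 | ethyl 5,7-dibromo-1H-indole-2-carboxylate | CCOC(=O)c1cc2cc(Br)cc(Br)c2[nH]1 | intermediate
8 | sodium 5,7-dibromo-1H-indole-2-carboxylate (not isolated) | [Na+].[O-]C(=O)c1cc2cc(Br)cc(Br)c2[nH]1 | intermediate
9 | 5,7-dibromo-1H-indole-2-carboxylic acid | OC(=O)c1cc2cc(Br)cc(Br)c2[nH]1 | intermediate
10 | 5,7-dibromo-1H-indole | Brc1cc(Br)c2[nH]ccc2c1 | intermediate
11 | 3,5,7-tribromo-1H-indole | Brc1cc(Br)c2[nH]cc(Br)c2c1 | target

**Step count and risks**
Total steps: 6. Longest linear sequence: 6 (1 → 2 → 5 → 7 → 9 → 10 → 11).

The three steps most likely to fail: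

Step 2 (aldol condensation). Ethyl azidoacetate decomposes under alkoxide, and the one-pot condensation can stall at the aldol stage or give a low yield. The fallback sets out from 3 (with 2) and comes back at 5. The aldol addition is run at −30 °C with 1.5 equiv NaOEt and quenched cold with aqueous NH4Cl, so that the β-hydroxy azido ester 4 is isolated. Compound 4 is then treated with MsCl and excess Et3N in CH2Cl2 at −20 °C to rt, which forms ethyl 2-azido-3-(3,5-dibromophenyl)-3-(methanesulfonyloxy)propanoate F1. F1 loses methanesulfonic acid by base-induced elimination in the same flask to give 5.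

Step 5 (decarboxylation). At 215 °C with copper, partial debromination, Ullmann-type coupling or tar formation is possible. The fallback sets out from 7 and comes back at 10. The ester is reduced with i-Bu2AlH (3.5 equiv, THF, −78 to 0 °C) to (5,7-dibromo-1H-indol-2-yl)methanol F2. F2 is oxidised with MnO2 (CH2Cl2, rt) to 5,7-dibromo-1H-indole-2-carbaldehyde F3. F3 is decarbonylated with catalytic RhCl3·3H2O and 1,3-bis(diphenylphosphino)propane in refluxing diglyme, which extrudes CO and gives 10 without copper.

Step 6 (C3 bromination). Over-bromination at C2 or decomposition of the free 3-bromoindole during work-up is possible. The fallback sets out from 10 and comes back at 11. The nitrogen is sulfonylated (NaH, PhSO2Cl, DMF, 0 °C) to give 5,7-dibromo-1-(phenylsulfonyl)-1H-indole F4. The attenuated ring of F4 is brominated once at C3 with Br2 (1.1 equiv, CH2Cl2, rt) to give crystalline, stable 3,5,7-tribromo-1-(phenylsulfonyl)-1H-indole F5. The sulfonyl group of F5 is removed with aqueous NaOH in THF/MeOH at 50 °C to give 11.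

Further compounds
F1 | step 2 | ethyl 2-azido-3-(3,5-dibromophenyl)-3-(methanesulfonyloxy)propanoate (racemic diastereomer mixture) | CCOC(=O)C(N=[N+]=[N-])C(OS(C)(=O)=O)c1cc(Br)cc(Br)c1
F2 | step 5 | (5,7-dibromo-1H-indol-2-yl)methanol | OCc1cc2cc(Br)cc(Br)c2[nH]1
F3 | step 5 | 5,7-dibromo-1H-indole-2-carbaldehyde | O=Cc1cc2cc(Br)cc(Br)c2[nH]1
F4 | step 6 | 5,7-dibromo-1-(phenylsulfonyl)-1H-indole | O=S(=O)(c1ccccc1)n1ccc2cc(Br)cc(Br)c21
F5 | step 6 | 3,5,7-tribromo-1-(phenylsulfonyl)-1H-indole | O=S(=O)(c1ccccc1)n1cc(Br)c2cc(Br)cc(Br)c21
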